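**Strategy.** The cyclohexane (C1 CHEt, C2 CHMe, C3 CHAr, C4 CHMe, C5 CHAr, C6 spiro) is cut at C4–C5 and C5–C6. The feature exploited is C5: a CH(aryl) carbon lying between C4 and the spiro carbon C6 of the dienone ring, i.e. an aryl aldehyde carbon that has made two C–C bonds, next to a C4 methyl group that can be carried as an epimerisable formyl group. One operation joins the silyl enol ether of a stereodefined 3,5-diaryl-4-methylheptanal (C1–C3 set) to 2,4,5-trimethoxybenzaldehyde dimethyl acetal, closes the ring by ipso attack of the C1 aryl group, and sets C4, C5 and C6.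

Key step: step 9

Assumption: the target SMILES fixes six stereocentres and no stereogenic axis, so rotamers about the aryl–C3 and aryl–C5 bonds are taken to interconvert and only the stereocentres are addressed.

Step 1
Reactants: 1 2,4,5-trimethoxybenzaldehyde
Product: 2 (±)-1-(2,4,5-trimethoxyphenyl)prop-2-en-1-ol
Conditions: CH2=CHMgBr, THF, 0 °C; aq. NH4Cl
Reagents that add atoms: vinylmagnesium bromide, C=C[Mg]Br
Why: Grignard 1,2-addition to an aryl aldehyde gives the racemic branched allylic alcohol, which is sufficient because both enantiomers converge on one allyl–iridium intermediate in the next step.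

Step 2
Reactants: 2 (±)-1-(2,4,5-trimethoxyphenyl)prop-2-en-1-ol; 3 propanal
Product: 4 (2S,3R)-2-methyl-3-(2,4,5-trimethoxyphenyl)pent-4-enal
Conditions: [Ir(cod)Cl]2 (3 mol %), (S)-configured 1,1'-binaphthyl-2,2'-diyl N-(5H-dibenzo[b,f]azepin-5-yl)phosphoramidite (12 mol %), (R)-α,α-bis[3,5-bis(trifluoromethyl)phenyl]prolinol trimethylsilyl ether (10 mol %), (MeO)2P(O)OH (promoter), 3 (3 equiv), ClCH2CH2Cl, 25 °C
Reagents that add atoms: none
Why: Stereodivergent dual catalysis (iridium-catalysed enantioconvergent allylic substitution merged with enamine catalysis) should give the branched aldehyde, the ligand antipode fixing the aryl-bearing carbon (ring C1, 3R here) and the amine antipode, by shielding one enamine face, fixing the methyl-bearing carbon (ring C2, 2S here) independently.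

Step 3
Reactants: 4 (2S,3R)-2-methyl-3-(2,4,5-trimethoxyphenyl)pent-4-enal
Product: 5 (2S,3R)-2-methyl-3-(2,4,5-trimethoxyphenyl)pentanal
Conditions: H2 (1 atm), 5% Pd/C, EtOAc, rt, short reaction time
Reagents that add atoms: none
Why: Heterogeneous hydrogenation of a monosubstituted alkene is much faster than aldehyde reduction or double-bond migration under neutral conditions, so the vinyl group should become the C1 ethyl group without change at either stereocentre.

Step 4
Reactants: 5 (2S,3R)-2-methyl-3-(2,4,5-trimethoxyphenyl)pentanal; 6 triethyl phosphonoacetate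
Product: 7 ethyl (2E,4R,5R)-4-methyl-5-(2,4,5-trimethoxyphenyl)hept-2-enoate
Conditions: LiCl, iPr2NEt, MeCN, rt
Reagents that add atoms: none
Why: Horner–Wadsworth–Emmons olefination under lithium chloride/amine conditions is E-selective and mild enough not to epimerise the α-branched aldehyde (the descriptor at the methyl-bearing carbon changes only through priorities).

Step 5
Reactants: 7 ethyl (2E,4R,5R)-4-methyl-5-(2,4,5-trimethoxyphenyl)hept-2-enoate; 8 2,4,5-trimethoxyphenylboronic acid
Product: 9 ethyl (3R,4S,5R)-4-methyl-3,5-bis(2,4,5-trimethoxyphenyl)heptanoate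
Conditions: [Rh(OH)((R)-binap)]2 (3 mol %), 8 (3 equiv), dioxane/H2O (10:1), 50 °C
Reagents that add atoms: none
Why: In this rhodium-catalysed asymmetric 1,4-addition of an arylboronic acid (Hayashi–Miyaura reaction) the (R)-binap aryl–rhodium species should deliver the aryl group to the Si face of C3 of the E-enoate (new 3R centre, anti to the C4 methyl group in the zigzag chain), a sense that the Felkin–Anh preference of the existing C4 centre should reinforce.

Step 6
Reactants: 9 ethyl (3R,4S,5R)-4-methyl-3,5-bis(2,4,5-trimethoxyphenyl)heptanoate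
Product: 10 (3R,4S,5R)-4-methyl-3,5-bis(2,4,5-trimethoxyphenyl)heptanal
Conditions: iBu2AlH (1.05 equiv), CH2Cl2, −78 °C; MeOH, then aq. potassium sodium tartrate
Reagents that add atoms: none
Why: Partial ester reduction with iBu2AlH at −78 °C stops at the aluminium hemiacetal, which releases the aldehyde only on work-up, and no stereocentre is α to the carbonyl group.

Step 7
Reactants: 10 (3R,4S,5R)-4-methyl-3,5-bis(2,4,5-trimethoxyphenyl)heptanal
Product: 11 trimethyl{[(3S,4S,5R)-4-methyl-3,5-bis(2,4,5-trimethoxyphenyl)hept-1-en-1-yl]oxy}silane (E/Z mixture)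
Conditions: Me3SiCl, NaI, Et3N, MeCN, rt; pentane extraction, used without chromatography
Reagents that add atoms: chlorotrimethylsilane, C[Si](C)(C)Cl
Why: Soft enolisation and O-silylation of the aldehyde with Me3SiI made in situ gives the silyl enol ether, whose geometry is irrelevant because the centres it could influence are later ionised (C5) or equilibrated (C4), while the three set centres are untouched (the C3 descriptor changes only through priorities).

Step 8
Reactants: 1 2,4,5-trimethoxybenzaldehyde
Product: 12 1-(dimethoxymethyl)-2,4,5-trimethoxybenzene (2,4,5-trimethoxybenzaldehyde dimethyl acetal)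
Conditions: HC(OMe)3 (neat), TsOH·H2O (1 mol %), rt; K2CO3, then filtration and removal of volatiles
Reagents that add atoms: trimethyl orthoformate, COC(OC)OC
Why: Acid-catalysed acetalisation with trimethyl orthoformate as methoxy source and dehydrating agent converts the aldehyde into the acetal that serves as 1,1-dielectrophile.

Step 9
Reactants: 11 trimethyl{[(3S,4S,5R)-4-methyl-3,5-bis(2,4,5-trimethoxyphenyl)hept-1-en-1-yl]oxy}silane; 12 1-(dimethoxymethyl)-2,4,5-trimethoxybenzene
Product: 15 (6S,7R,8S,9S,10R,11R)-7-ethyl-10-formyl-1,4-dimethoxy-8-methyl-9,11-bis(2,4,5-trimethoxyphenyl)spiro[5.5]undeca-1,4-dien-3-one, via β-methoxy aldehyde adduct 13 (not isolated), via O-methyl spiro-oxocarbenium triflate 14 (not isolated)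
Conditions: Me3SiOTf (0.1 equiv), CH2Cl2, −78 °C; then Me3SiOTf (1.5 equiv), −78 → −20 °C; aq. NaHCO3
Reagents that add atoms: water, O
Why: Proposed new method: Me3SiOTf ionises acetal 12 to an aryl-stabilised oxocarbenium ion that is attacked by the enol ether carbon of 11 (Mukaiyama-type addition, C4–C5 bond), and the benzylic methyl ether of adduct 13 then ionises again under excess Me3SiOTf to a cation (or, after reversible proton loss, the O-silylated enal, an equivalent electrophile) that is captured by the ipso carbon of the C1 aryl ring (C5–C6 bond) to give oxocarbenium ion 14, which is hydrolysed to the dienone on quenching. The closest known reactions are silyl triflate-catalysed additions of silyl enol ethers to aryl acetals, double Friedel–Crafts reactions of benzaldehyde acetals as 1,1-dielectrophiles, and cationic ipso spirocyclisations para to a methoxy group, whose combination in one flask is new. The cyclohexane closes by a six-membered, chair-like ipso (spiro) Friedel–Crafts attack of the arene on the C5 cation, the C4–C5 bond having been made intermolecularly just before. C5 is set in that transition state with its aryl group equatorial relative to the preset C1–C3 centres, C6 is set by the arene rotamer that puts the small CH arm axial, syn to the axial C2 methyl group, and the methoxy-bearing arm equatorial, and C4 should end with the formyl group equatorial between two equatorial aryl groups through enolisation under the acidic conditions. The step needs six-ring ipso closure to beat five-ring ortho closure by the C3 aryl group (indane formation) and loss of the para rather than the ortho O-methyl group, which is secured because the ipso carbon is activated by a para and an ortho methoxy group whereas the competing ortho carbon has only one, and because the cross-conjugated 2,5-dienone is the more stable product.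

Step 10
Reactants: 15 (6S,7R,8S,9S,10R,11R)-7-ethyl-10-formyl-1,4-dimethoxy-8-methyl-9,11-bis(2,4,5-trimethoxyphenyl)spiro[5.5]undeca-1,4-dien-3-one
Product: 16 (6S,7R,8S,9S,10R,11R)-7-ethyl-10-(hydroxymethyl)-1,4-dimethoxy-8-methyl-9,11-bis(2,4,5-trimethoxyphenyl)spiro[5.5]undeca-1,4-dien-3-one
Conditions: NaBH4, MeOH/CH2Cl2, −40 °C
Reagents that add atoms: none
Why: In this chemoselective hydride reduction the aldehyde is far more electrophilic than the donor-substituted cross-conjugated dienone (a vinylogous ester), so only the formyl group should be reduced and C4 keeps its equatorial substituent.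

Step 11
Reactants: 16 (6S,7R,8S,9S,10R,11R)-7-ethyl-10-(hydroxymethyl)-1,4-dimethoxy-8-methyl-9,11-bis(2,4,5-trimethoxyphenyl)spiro[5.5]undeca-1,4-dien-3-one
Product: 17 (6S,7R,8S,9S,10R,11R)-7-ethyl-10-(iodomethyl)-1,4-dimethoxy-8-methyl-9,11-bis(2,4,5-trimethoxyphenyl)spiro[5.5]undeca-1,4-dien-3-one
Conditions: PPh3, I2, imidazole, toluene, rt → 60 °C
Reagents that add atoms: iodine, I-I
Why: Appel-type iodination converts the primary alcohol into the iodide by SN2 displacement of an alkoxyphosphonium ion under neutral conditions that leave the dienone and the aryl ethers alone.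

Step 12
Reactants: 17 (6S,7R,8S,9S,10R,11R)-7-ethyl-10-(iodomethyl)-1,4-dimethoxy-8-methyl-9,11-bis(2,4,5-trimethoxyphenyl)spiro[5.5]undeca-1,4-dien-3-one
Product: 18 tatanan B, (6S,7R,8S,9S,10R,11R)-7-ethyl-1,4-dimethoxy-8,10-dimethyl-9,11-bis(2,4,5-trimethoxyphenyl)spiro[5.5]undeca-1,4-dien-3-one
Conditions: Bu3SnH, AIBN (cat.), toluene, 80 °C
Reagents that add atoms: none
Why: In this radical chain dehalogenation the primary radical should take hydrogen from the stannane faster than it can reach the dienone or arene π systems, which the chair holds away from the equatorial CH2 group, giving the C4 methyl group without change at any stereocentre.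

**Compound list**

For 15–18 the chair has Et (C1), aryl (C3), the C4 substituent and aryl (C5) equatorial, Me (C2) axial, and the methoxy-bearing dienone arm equatorial at C6.

1 | 2,4,5-trimethoxybenzaldehyde | COc1cc(OC)c(C=O)cc1OC | starting material
2 | (±)-1-(2,4,5-trimethoxyphenyl)prop-2-en-1-ol | C=CC(O)c1cc(OC)c(OC)cc1OC | intermediate
3 | propanal | CCC=O | starting material
4 | (2S,3R)-2-methyl-3-(2,4,5-trimethoxyphenyl)pent-4-enal | C=C[C@@H](c1cc(OC)c(OC)cc1OC)[C@H](C)C=O | intermediate
5 | (2S,3R)-2-methyl-3-(2,4,5-trimethoxyphenyl)pentanal | CC[C@@H](c1cc(OC)c(OC)cc1OC)[C@H](C)C=O | intermediate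
6 | triethyl phosphonoacetate | CCOC(=O)CP(=O)(OCC)OCC | starting material
7 | ethyl (2E,4R,5R)-4-methyl-5-(2,4,5-trimethoxyphenyl)hept-2-enoate | CC[C@@H](c1cc(OC)c(OC)cc1OC)[C@H](C)/C=C/C(=O)OCC | intermediate
8 | 2,4,5-trimethoxyphenylboronic acid | COc1cc(OC)c(B(O)O)cc1OC | starting material
9 | ethyl (3R,4S,5R)-4-methyl-3,5-bis(2,4,5-trimethoxyphenyl)heptanoate | CC[C@@H](c1cc(OC)c(OC)cc1OC)[C@H](C)[C@H](c1cc(OC)c(OC)cc1OC)CC(=O)OCC | intermediate
10 | (3R,4S,5R)-4-methyl-3,5-bis(2,4,5-trimethoxyphenyl)heptanal | CC[C@@H](c1cc(OC)c(OC)cc1OC)[C@H](C)[C@H](c1cc(OC)c(OC)cc1OC)CC=O | intermediate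
11 | trimethyl{[(3S,4S,5R)-4-methyl-3,5-bis(2,4,5-trimethoxyphenyl)hept-1-en-1-yl]oxy}silane, E/Z mixture | CC[C@@H](c1cc(OC)c(OC)cc1OC)[C@H](C)[C@H](c1cc(OC)c(OC)cc1OC)C=CO[Si](C)(C)C | intermediate
12 | 1-(dimethoxymethyl)-2,4,5-trimethoxybenzene | COC(OC)c1cc(OC)c(OC)cc1OC | intermediate
13 | (3S,4S,5R)-2-[methoxy(2,4,5-trimethoxyphenyl)methyl]-4-methyl-3,5-bis(2,4,5-trimethoxyphenyl)heptanal, epimers at C2 and at the methoxy-bearing carbon | CC[C@@H](c1cc(OC)c(OC)cc1OC)[C@H](C)[C@H](c1cc(OC)c(OC)cc1OC)C(C=O)C(OC)c1cc(OC)c(OC)cc1OC | intermediate (not isolated)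
14 | O-methyl oxocarbenium triflate of 15 (3-methoxy dienyl cation, stereocentres as in 15) | CC[C@@H]1[C@H](C)[C@H](c2cc(OC)c(OC)cc2OC)[C@@H](C=O)[C@H](c2cc(OC)c(OC)cc2OC)[C@]12C=C(OC)C(=[O+]C)C=C2OC.[O-]S(=O)(=O)C(F)(F)F | intermediate (not isolated)
15 | (6S,7R,8S,9S,10R,11R)-7-ethyl-10-formyl-1,4-dimethoxy-8-methyl-9,11-bis(2,4,5-trimethoxyphenyl)spiro[5.5]undeca-1,4-dien-3-one | CC[C@@H]1[C@H](C)[C@H](c2cc(OC)c(OC)cc2OC)[C@@H](C=O)[C@H](c2cc(OC)c(OC)cc2OC)[C@]12C=C(OC)C(=O)C=C2OC | intermediate
16 | (6S,7R,8S,9S,10R,11R)-7-ethyl-10-(hydroxymethyl)-1,4-dimethoxy-8-methyl-9,11-bis(2,4,5-trimethoxyphenyl)spiro[5.5]undeca-1,4-dien-3-one | CC[C@@H]1[C@H](C)[C@H](c2cc(OC)c(OC)cc2OC)[C@@H](CO)[C@H](c2cc(OC)c(OC)cc2OC)[C@]12C=C(OC)C(=O)C=C2OC | intermediate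
17 | (6S,7R,8S,9S,10R,11R)-7-ethyl-10-(iodomethyl)-1,4-dimethoxy-8-methyl-9,11-bis(2,4,5-trimethoxyphenyl)spiro[5.5]undeca-1,4-dien-3-one | CC[C@@H]1[C@H](C)[C@H](c2cc(OC)c(OC)cc2OC)[C@@H](CI)[C@H](c2cc(OC)c(OC)cc2OC)[C@]12C=C(OC)C(=O)C=C2OC | intermediate
18 | tatanan B, (6S,7R,8S,9S,10R,11R)-7-ethyl-1,4-dimethoxy-8,10-dimethyl-9,11-bis(2,4,5-trimethoxyphenyl)spiro[5.5]undeca-1,4-dien-3-one | CC[C@@H]1[C@H](C)[C@H](c2cc(OC)c(OC)cc2OC)[C@@H](C)[C@H](c2cc(OC)c(OC)cc2OC)[C@]12C=C(OC)C(=O)C=C2OC | target

**Totals and risks**

Total step count: 12. Longest linear sequence: 11 steps (steps 1–7 and 9–12, from 2,4,5-trimethoxybenzaldehyde); step 8 is a one-step branch.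

Step 9 (the step that carries the label). What may go wrong:
- the cation may lose a proton to the conjugated enal and not be re-activated;
- ortho Friedel–Crafts closure by the C3 aryl group (five-membered ring) may compete with ipso closure;
- the ipso closure may reverse or the dienone may rearrange under prolonged acid;
- control at C5 or C6 may be poor.

The fallback sets out from 11 and 12 and comes back at 15. It replaces the one-flask cascade by two separate reactions of known type with an isolated intermediate. A Mukaiyama addition with Me3SiOTf (5 mol %) in CH2Cl2 at −78 °C, quenched with pyridine, should give adduct 13, which is isolated. The benzylic methyl ether of 13 is then ionised with BF3·OEt2 in CH2Cl2 (−40 → 0 °C) or catalytic TfOH in (CF3)2CHOH, a conventional cationic ipso spirocyclisation para to a methoxy group. Aqueous work-up and, if needed, equilibration of C4 with Et3N should give 15.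

Step 5. What may go wrong:
- protodeboronation of the electron-rich, ortho-substituted boronic acid may outrun transmetalation;
- insertion into the γ-branched enoate may be slow;
- facial control at C3 may be insufficient.

The fallback sets out from 7 and comes back at 9. It is a substrate-controlled copper-mediated conjugate addition: (2,4,5-trimethoxyphenyl)magnesium bromide F1, made from 1-bromo-2,4,5-trimethoxybenzene and Mg in THF, is added to 7 with CuBr·SMe2 and Me3SiCl in THF at −78 → −30 °C. Felkin–Anh control by the C4 centre (aryl anti to the C5 branch) should favour the same C3 epimer, and hydrolytic work-up gives 9.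

Step 2. What may go wrong:
- the acid promoter may ionise the very electron-rich allylic alcohol outside the iridium cycle, eroding control at the aryl-bearing carbon;
- enamine attack on the hindered ortho-substituted allyl complex may be slow;
- the α-centre of the product aldehyde may epimerise.

The fallback sets out from propanal 3 and comes back at 5, so steps 1–3 are not needed. It uses auxiliary control throughout:
- Horner–Wadsworth–Emmons reaction of 3 with the known reagent diethyl {2-[(4S)-4-benzyl-2-oxo-1,3-oxazolidin-3-yl]-2-oxoethyl}phosphonate (LiCl, iPr2NEt, MeCN) should give (4S)-4-benzyl-3-[(2E)-pent-2-enoyl]-1,3-oxazolidin-2-one F2.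
- Copper-mediated conjugate addition of (2,4,5-trimethoxyphenyl)magnesium bromide F3 (CuBr·SMe2, THF, −40 °C), anti to the benzyl group of the chelated s-cis imide, should give (4S)-4-benzyl-3-[(3R)-3-(2,4,5-trimethoxyphenyl)pentanoyl]-1,3-oxazolidin-2-one F4.
- Evans methylation (NaN(SiMe3)2, MeI, THF, −78 °C) should give (4S)-4-benzyl-3-[(2S,3R)-2-methyl-3-(2,4,5-trimethoxyphenyl)pentanoyl]-1,3-oxazolidin-2-one F5.
- LiBH4 reduction removes the auxiliary and should give (2S,3R)-2-methyl-3-(2,4,5-trimethoxyphenyl)pentan-1-ol F6.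
- Dess–Martin oxidation gives 5.

**Further compounds**
F0 | step 9 | none | none
F1 | step 5 | (2,4,5-trimethoxyphenyl)magnesium bromide | COc1cc(OC)c([Mg]Br)cc1OC
F2 | step 2 | (4S)-4-benzyl-3-[(2E)-pent-2-enoyl]-1,3-oxazolidin-2-one | CC/C=C/C(=O)N1[C@@H](Cc2ccccc2)COC1=O
F3 | step 2 | (2,4,5-trimethoxyphenyl)magnesium bromide | COc1cc(OC)c([Mg]Br)cc1OC
F4 | step 2 | (4S)-4-benzyl-3-[(3R)-3-(2,4,5-trimethoxyphenyl)pentanoyl]-1,3-oxazolidin-2-one | CC[C@@H](c1cc(OC)c(OC)cc1OC)CC(=O)N1[C@@H](Cc2ccccc2)COC1=O
F5 | step 2 | (4S)-4-benzyl-3-[(2S,3R)-2-methyl-3-(2,4,5-trimethoxyphenyl)pentanoyl]-1,3-oxazolidin-2-one | CC[C@@H](c1cc(OC)c(OC)cc1OC)[C@H](C)C(=O)N1[C@@H](Cc2ccccc2)COC1=O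
F6 | step 2 | (2S,3R)-2-methyl-3-(2,4,5-trimethoxyphenyl)pentan-1-ol | CC[C@@H](c1cc(OC)c(OC)cc1OC)[C@H](C)CO
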